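## The problem

The target 18 is a 3-methoxyflavone: a 4H-chromen-4-one (ring A fused to the pyranone ring C) that carries ring B at C2. Ring A is a phloroglucinol ring with free hydroxyls at C5 and C7, ring B carries 2'-OH, 4'-OMe and 5'-OAc, and C3 carries OMe. There is no stereocentre in 18; the one sp3 centre met on the way (C2 of a flavan-3-one) is racemic, controls nothing and is flattened before the end. The real task is to tell four phenolic oxygens apart: three end free and one ends as an acetate that cannot be put on selectively at the last stage. The aryl acetate is also the fragile group: carbonate, alkoxides, free phenoxides and Grignard reagents cleave or transfer it, so it tolerates only neutral or mildly acidic steps, and the other three phenols must be unmasked under neutral conditions after it is in place. Ring C has to finish with oxygen on C3 and a carbonyl on C4 next to a very electron-rich ring A. The feature that opens the chosen route is that C3 bears oxygen and C4 is bonded to C4a, one of two equivalent carbons ortho to O1 on a symmetric 3,5-dioxygenated aryl ether. An electrophilic carbon at C4 flanked by a C3 carbonyl can therefore close ring C on either of them with no regiochemical question.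

## Retrosynthesis

Target 18 is traced to the tribenzyl ether 17 by cutting the three benzyl–oxygen bonds at O5, O7 and O2'. Hydrogenolysis is the one global deprotection that can be trusted to leave an aryl acetate alone; acid- or fluoride-labile groups on the phloroglucinol ring would be less dependable in the earlier steps. Compound 17 has the same skeleton, but the acetate is its only ester among ethers, so the selectivity problem is gone. The forward step only has to spare the acetate and the pyranone double bond.

Compound 17 comes from the flavonol 16 by cutting the O3–CH3 bond, and 16 from the flavan-3-one 14 by removing the C4 oxygen; the 3,4-dione 15 is the tautomer through which 16 forms. Bringing C4 in as a carbonyl would mean acylating ring A, which is the logic of the chalcone routes discussed below. Here the C3 oxygen is already a ketone and C4 is a methylene activated by both ring A and the carbonyl, so one α-oxidation and a tautomerisation give the aromatic pyranone. Compound 14 lacks one oxygen and one methyl group and has a stereocentre that needs no control. The forward steps must oxidise C4 and not C2, and must methylate O3 without a base that would move the acetate.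

Compound 14 is cut at C4–C4a, which opens ring C and leads to the aryl propargyl ether 13. Among the ring C bonds this is the one that can be formed without any prior functionalisation of ring A: an α-oxo carbene generated from the terminal alkyne attacks an unsubstituted ortho carbon, and the two ortho carbons are equivalent. The same operation delivers the C3 oxygen. Compound 13 is acyclic between the two arenes and is made of three simple parts. The forward reaction must oxidise the alkyne faster than the electron-rich arene adds to it, and must not ionise the benzylic propargylic C–O bond.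

Compound 13 is related to the silyl ether 11 by exchange of acetyl for triisopropylsilyl on O5' (phenol 12 in passing), and 11 is cut at the O1–C2 bond into the propargylic alcohol 9 and the phenol 10. The acetate is introduced only here because every earlier step uses carbonate, a Grignard reagent or a phenoxide, while every later step is neutral. The acetate also lowers the nucleophilicity of ring B just before the carbene is generated. The O1–C2 cut is preferred to an aryl–oxygen cut because 10 is a bought phenol and 9 an activated secondary alcohol, which suits a Mitsunobu etherification. That reaction must alkylate 10 on oxygen and not on carbon.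

Compound 9 is cut at C2–C3 into the aldehyde 7 and the acetylide 8. This is the shortest way to the three-carbon unit, since the alkyne carbons become C3 and C4. The new carbinol centre may be racemic.

Compound 7 goes back through 5 and 4 to 2 and vanillin 1, with 3 and 6 as passing intermediates. Vanillin supplies the adjacent 4'-OMe/5'-O pair with the 5'-oxygen already distinct. A Baeyer–Villiger step turns the formyl carbon into the 2'-oxygen, which is benzylated. Formylation then returns one carbon to the position para to OMe and ortho to OBn, the only doubly activated open site. Each step is a standard arene manipulation; the only demand is that the silyl ether survives them.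

## Roads not taken

Alternative 1: The flavone is cut at O1–C8a and C4–C4a, so ring A is delivered as an aryne and ring C is closed later from a chalcone. In the forward direction fluoride releases the aryne from the silyl triflate A3. The carboxylate of the α-methoxycinnamic acid A2 adds to the aryne carbon remote from the neighbouring benzyloxy group, and the aryl anion takes over the acyl group, giving the 2'-hydroxy-α-methoxychalcone A1.
- Merits: C4 arrives as a carbonyl and O3 already carries its methyl group, so neither the α-oxidation nor the late methylation of the chosen route is needed. The 3-alkoxy group of the aryne fixes the regiochemistry, and the union is convergent.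
- Weak points: the key step closes no ring, so an oxidative cyclisation of A1 (oxa-Michael addition and dehydrogenation) must follow, and it competes with five-membered closure. A3 costs several steps from the very phenol 10 that the chosen route uses as bought. The phenol freed in A1 can add to a second aryne. The basic fluoride step forces an acetal placeholder on O5', which costs a deprotection and an acetylation.
- Comparison: this road is better in redox economy. The chosen plan sets against it a key step that forms ring C directly, a ring A that needs no pre-functionalisation, and a step count expected to be lower.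

Alternative 2: Ring A is taken apart at C4a–C5 while rings B and C stay. Heating the acyl Meldrum's acid A5 would release an acylketene tethered through C8. Its ketene carbon is to be attacked by the pyranone carbon that becomes C4a, and enolisation aromatises ring A to give A4, the 2'-O-benzyl ether of 18.
- Merits: ring A appears with both hydroxyls free, the acetate is already in place, the step is neutral and thermal, and one hydrogenolysis leads from A4 to 18. That end game is shorter than the three steps that follow the key step of the chosen route, and fewer protecting groups are used.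
- Weak points: A5 needs a long linear build-up of a 2-aryl-3-methoxy-4-pyranone with an acetic acid side chain. The pyranone carbon next to the carbonyl is a poor nucleophile, and its C-acylation by a ketene has no close model. The acylketene has easier exits: dimerisation, capture by adventitious nucleophiles, or closure on its own enol.
- Comparison: the end game is better, but the key step would be new chemistry on a costly precursor. The chosen key step belongs to an established reaction class, and its precursor 13 is seven steps from 1.

Alternative 3: Ring C is cut at C3–C4 and O1–C8a. The enolate of the α-methoxy ketone A7 is C-acylated by the acid chloride A8, and the oxygen of the resulting diketone enolate displaces an ortho fluoride, giving the 5,7-difluoro-3-methoxyflavone A6 in one flask.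
- Merits: this ring closure is well established, C4 and the O3 methyl group are in place from the start, A8 is commercial, and the sequence is short.
- Weak points: the two ring A oxygens are still missing after the key step. Both fluorides must be exchanged for benzyloxy groups by nucleophilic aromatic substitution on a chromone. The second exchange is slowed by the first alkoxy group, and the alkoxide can add at C2 and open ring C. The strong bases force an acetal placeholder on O5' (two extra steps), and A7 needs about as many steps from 1 as 13 does.
- Comparison: the ring closure is better precedented and more scalable than a gold carbene step, no α-oxidation is required, and the road is at least as short. The chosen plan sets against it that ring A enters with its oxygens in place, so no forcing substitution is run on the finished chromone, and that every step after the acetate is installed is neutral.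

Key step: step 8

Assumption: 3,5-bis(benzyloxy)phenol 10 and ethynylmagnesium bromide 8 (solution in THF) are purchased; all intermediates with the C2 stereocentre are handled as racemates.

## Route

Step 1
Reactants: 1 vanillin
Product: 2 3-methoxy-4-[(triisopropylsilyl)oxy]benzaldehyde
Conditions: TIPSCl, imidazole, DMF, rt
Reagents that add atoms: chlorotriisopropylsilane, CC(C)[Si](Cl)(C(C)C)C(C)C
Why: Imidazole-promoted O-silylation of the only phenol. The triisopropylsilyl ether should withstand carbonate, the Vilsmeier salt and the Grignard reagent, and is later removed by fluoride without touching benzyl ethers.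

Step 2
Reactants: 2 3-methoxy-4-[(triisopropylsilyl)oxy]benzaldehyde
Product: 4 3-methoxy-4-[(triisopropylsilyl)oxy]phenol, via aryl formate 3 (not isolated)
Conditions: mCPBA, CH2Cl2, 0 °C → rt; then Et3N, MeOH, rt
Reagents that add atoms: 3-chloroperbenzoic acid (mCPBA), O=C(OO)c1cccc(Cl)c1
Why: Baeyer–Villiger (Dakin-type) oxidation, in which the electron-rich para-silyloxy aryl group migrates in preference to hydride. The aryl formate is then methanolysed under conditions too mild to cleave the hindered aryl silyl ether.

Step 3
Reactants: 4 3-methoxy-4-[(triisopropylsilyl)oxy]phenol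
Product: 5 [4-(benzyloxy)-2-methoxyphenoxy]triisopropylsilane
Conditions: BnBr, K2CO3, acetone, reflux
Reagents that add atoms: benzyl bromide, BrCc1ccccc1
Why: Williamson etherification of the free phenol; carbonate in acetone should leave the bulky aryl silyl ether intact.

Step 4
Reactants: 5 [4-(benzyloxy)-2-methoxyphenoxy]triisopropylsilane
Product: 7 2-(benzyloxy)-4-methoxy-5-[(triisopropylsilyl)oxy]benzaldehyde, via aryl iminium salt 6 (not isolated)
Conditions: POCl3, DMF, 0 → 60 °C; then ice-cold aq NaOAc
Reagents that add atoms: N,N-dimethylformamide, CN(C)C=O; water, O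
Why: Vilsmeier–Haack formylation. The carbon para to OMe and ortho to OBn is the only open position activated by two alkoxy groups and not flanked by two substituents, the pattern 1,2,4-trialkoxybenzenes follow; buffered hydrolysis of the iminium salt frees the aldehyde.

Step 5
Reactants: 7 2-(benzyloxy)-4-methoxy-5-[(triisopropylsilyl)oxy]benzaldehyde; 8 ethynylmagnesium bromide
Product: 9 rac-1-{2-(benzyloxy)-4-methoxy-5-[(triisopropylsilyl)oxy]phenyl}prop-2-yn-1-ol
Conditions: 8 (0.5 M in THF, 1.3 equiv), THF, −78 → 0 °C; then sat. aq NH4Cl
Reagents that add atoms: none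
Why: Grignard 1,2-addition of the acetylide to the aldehyde. The carbinol centre forms as a racemate, which is acceptable because it becomes the sp2 carbon C2 in step 9.

Step 6
Reactants: 9 rac-1-{2-(benzyloxy)-4-methoxy-5-[(triisopropylsilyl)oxy]phenyl}prop-2-yn-1-ol; 10 3,5-bis(benzyloxy)phenol
Product: 11 rac-{4-(benzyloxy)-5-[1-(3,5-bis(benzyloxy)phenoxy)prop-2-yn-1-yl]-2-methoxyphenoxy}triisopropylsilane
Conditions: PPh3, DIAD, THF, 0 °C → rt
Reagents that add atoms: none
Why: Mitsunobu etherification: the phenol (pKa about 9–10) protonates the betaine and its oxygen displaces the activated secondary propargylic alcohol under neutral conditions. The steric course is irrelevant for a racemate.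

Step 7
Reactants: 11 rac-{4-(benzyloxy)-5-[1-(3,5-bis(benzyloxy)phenoxy)prop-2-yn-1-yl]-2-methoxyphenoxy}triisopropylsilane
Product: 13 rac-4-(benzyloxy)-5-{1-[3,5-bis(benzyloxy)phenoxy]prop-2-yn-1-yl}-2-methoxyphenyl acetate, via free phenol 12 (not isolated)
Conditions: TBAF, AcOH, THF, 0 °C; then Ac2O, Et3N, DMAP (cat.), 0 °C → rt
Reagents that add atoms: acetic anhydride, CC(=O)OC(C)=O
Why: Fluoride cleaves the aryl Si–O bond while acetic acid buffers the phenoxide so that the propargylic C–H is not deprotonated, and the phenol is acetylated in the same flask by DMAP-catalysed acyl transfer. From here on no basic or nucleophilic reagent meets the acetate.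

Step 8
Reactants: 13 rac-4-(benzyloxy)-5-{1-[3,5-bis(benzyloxy)phenoxy]prop-2-yn-1-yl}-2-methoxyphenyl acetate
Product: 14 rac-2-[5-acetoxy-2-(benzyloxy)-4-methoxyphenyl]-5,7-bis(benzyloxy)chroman-3-one
Conditions: [2-(tBu)2P-3,4,5,6-Me4-2',4',6'-iPr3-biphenyl]AuNTf2 (5 mol %), 2,6-dichloropyridine N-oxide (1.5 equiv), 1,2-dichloroethane, rt
Reagents that add atoms: 2,6-dichloropyridine N-oxide, [O-][n+]1c(Cl)cccc1Cl
Why: Gold-catalysed alkyne oxidation followed by intramolecular carbene arylation, the known route from aryl propargyl ethers to chroman-3-ones. The cationic monovalent gold complex binds the terminal alkyne, the N-oxide oxygen adds to the internal carbon, and loss of 2,6-dichloropyridine from the vinylgold species leaves an α-oxo gold carbene on the terminal carbon. The carbene carbon is attacked by the ring A carbon ortho to the ether oxygen, which is also ortho and para to the two benzyloxy groups, and rearomatisation with protodeauration gives the C4 methylene. Ring C closes as a six-membered ring by electrophilic aromatic substitution, exo with respect to the carbon–gold bond. No stereocentre is created; the existing C2 centre stays racemic and is removed in step 9. The step needs chemoselectivity for oxidation over direct 6-endo hydroarylation, which an excess of the strongly nucleophilic N-oxide and the hindered electron-rich biaryl phosphine should secure, the ligand also shielding the carbene from a second oxidation. Site selectivity comes from the substrate: the two ortho carbons of ring A are equivalent and triply activated, whereas the only reachable carbon of ring B would close a five-membered ring and is deactivated by the adjacent acetate. The weakly basic, hindered 2,6-dichloropyridine does not bind gold, so no acid additive is needed and the ionisable benzylic propargylic C–O bond never meets a strong Brønsted acid.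

Step 9
Reactants: 14 rac-2-[5-acetoxy-2-(benzyloxy)-4-methoxyphenyl]-5,7-bis(benzyloxy)chroman-3-one
Product: 16 2-[5-acetoxy-2-(benzyloxy)-4-methoxyphenyl]-5,7-bis(benzyloxy)-3-hydroxy-4H-chromen-4-one, via chromane-3,4-dione 15 (not isolated)
Conditions: SeO2 (1.5 equiv), 1,4-dioxane/H2O (30:1), 80 °C
Reagents that add atoms: selenium dioxide, O=[Se]=O
Why: Riley oxidation: SeO2 should attack the enol toward C4, which is conjugated with ring A and whose methylene is activated by both aryl and carbonyl, to give the 3,4-dione. The dione tautomerises through its C2–H to the aromatic 3-hydroxy-4-pyranone, which erases the C2 stereocentre.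

Step 10
Reactants: 16 2-[5-acetoxy-2-(benzyloxy)-4-methoxyphenyl]-5,7-bis(benzyloxy)-3-hydroxy-4H-chromen-4-one
Product: 17 2-[5-acetoxy-2-(benzyloxy)-4-methoxyphenyl]-5,7-bis(benzyloxy)-3-methoxy-4H-chromen-4-one
Conditions: MeOH, PPh3, DIAD, THF, 0 °C → rt
Reagents that add atoms: methanol, CO
Why: Mitsunobu O-methylation: the acidic flavonol 3-OH (pKa about 9) is alkylated by the methoxyphosphonium ion under neutral conditions. No carbonate or free flavonolate is present to cleave or transfer the aryl acetate.

Step 11
Reactants: 17 2-[5-acetoxy-2-(benzyloxy)-4-methoxyphenyl]-5,7-bis(benzyloxy)-3-methoxy-4H-chromen-4-one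
Product: 18 5-(5,7-dihydroxy-3-methoxy-4-oxo-4H-chromen-2-yl)-4-hydroxy-2-methoxyphenyl acetate (5,7,2',5'-tetrahydroxy-3,4'-dimethoxyflavone 5'-acetate)
Conditions: H2 (1 atm), 10% Pd/C, EtOAc/THF, rt
Reagents that add atoms: none
Why: Heterogeneous hydrogenolysis of three aryl benzyl ethers in an aprotic solvent. The aryl acetate, the methyl ethers and the tetrasubstituted C2=C3 bond of the pyranone should be inert, and the acetate has no neighbouring hydroxyl to migrate to.

## Compound list

1 | vanillin | COc1cc(C=O)ccc1O | starting material
2 | 3-methoxy-4-[(triisopropylsilyl)oxy]benzaldehyde | COc1cc(C=O)ccc1O[Si](C(C)C)(C(C)C)C(C)C | intermediate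
3 | 3-methoxy-4-[(triisopropylsilyl)oxy]phenyl formate | COc1cc(OC=O)ccc1O[Si](C(C)C)(C(C)C)C(C)C | intermediate
4 | 3-methoxy-4-[(triisopropylsilyl)oxy]phenol | COc1cc(O)ccc1O[Si](C(C)C)(C(C)C)C(C)C | intermediate
5 | [4-(benzyloxy)-2-methoxyphenoxy]triisopropylsilane | COc1cc(OCc2ccccc2)ccc1O[Si](C(C)C)(C(C)C)C(C)C | intermediate
6 | N-{[2-(benzyloxy)-4-methoxy-5-(triisopropylsilyloxy)phenyl]methylidene}-N-methylmethanaminium chloride | COc1cc(OCc2ccccc2)c(C=[N+](C)C)cc1O[Si](C(C)C)(C(C)C)C(C)C.[Cl-] | intermediate
7 | 2-(benzyloxy)-4-methoxy-5-[(triisopropylsilyl)oxy]benzaldehyde | COc1cc(OCc2ccccc2)c(C=O)cc1O[Si](C(C)C)(C(C)C)C(C)C | intermediate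
8 | ethynylmagnesium bromide | C#C[Mg]Br | starting material
9 | rac-1-{2-(benzyloxy)-4-methoxy-5-[(triisopropylsilyl)oxy]phenyl}prop-2-yn-1-ol | C#CC(O)c1cc(O[Si](C(C)C)(C(C)C)C(C)C)c(OC)cc1OCc1ccccc1 | intermediate
10 | 3,5-bis(benzyloxy)phenol | Oc1cc(OCc2ccccc2)cc(OCc2ccccc2)c1 | starting material
11 | rac-{4-(benzyloxy)-5-[1-(3,5-bis(benzyloxy)phenoxy)prop-2-yn-1-yl]-2-methoxyphenoxy}triisopropylsilane | C#CC(Oc1cc(OCc2ccccc2)cc(OCc2ccccc2)c1)c1cc(O[Si](C(C)C)(C(C)C)C(C)C)c(OC)cc1OCc1ccccc1 | intermediate
12 | rac-4-(benzyloxy)-5-{1-[3,5-bis(benzyloxy)phenoxy]prop-2-yn-1-yl}-2-methoxyphenol | C#CC(Oc1cc(OCc2ccccc2)cc(OCc2ccccc2)c1)c1cc(O)c(OC)cc1OCc1ccccc1 | intermediate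
13 | rac-4-(benzyloxy)-5-{1-[3,5-bis(benzyloxy)phenoxy]prop-2-yn-1-yl}-2-methoxyphenyl acetate | C#CC(Oc1cc(OCc2ccccc2)cc(OCc2ccccc2)c1)c1cc(OC(C)=O)c(OC)cc1OCc1ccccc1 | intermediate
14 | rac-2-[5-acetoxy-2-(benzyloxy)-4-methoxyphenyl]-5,7-bis(benzyloxy)chroman-3-one | O=C1Cc2c(OCc3ccccc3)cc(OCc3ccccc3)cc2OC1c1cc(OC(C)=O)c(OC)cc1OCc1ccccc1 | intermediate
15 | rac-2-[5-acetoxy-2-(benzyloxy)-4-methoxyphenyl]-5,7-bis(benzyloxy)chromane-3,4-dione | O=C1C(=O)c2c(OCc3ccccc3)cc(OCc3ccccc3)cc2OC1c1cc(OC(C)=O)c(OC)cc1OCc1ccccc1 | intermediate
16 | 2-[5-acetoxy-2-(benzyloxy)-4-methoxyphenyl]-5,7-bis(benzyloxy)-3-hydroxy-4H-chromen-4-one | O=c1c(O)c(-c2cc(OC(C)=O)c(OC)cc2OCc2ccccc2)oc2cc(OCc3ccccc3)cc(OCc3ccccc3)c12 | intermediate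
17 | 2-[5-acetoxy-2-(benzyloxy)-4-methoxyphenyl]-5,7-bis(benzyloxy)-3-methoxy-4H-chromen-4-one | COc1c(-c2cc(OC(C)=O)c(OC)cc2OCc2ccccc2)oc2cc(OCc3ccccc3)cc(OCc3ccccc3)c2c1=O | intermediate
18 | 5,7,2',5'-tetrahydroxy-3,4'-dimethoxyflavone 5'-acetate | COc1cc(O)c(-c2oc3cc(O)cc(O)c3c(=O)c2OC)cc1OC(C)=O | target

## Step count and risks

Total step count: 11. Longest linear sequence: 11 steps, from vanillin 1 to 18; compounds 8 and 10 enter as purchased reagents.

Least certain steps, most critical first:

**Step 8 (key step).** Three processes can divert the substrate:
- direct 6-endo hydroarylation of the gold-bound alkyne by the very electron-rich ring A before the N-oxide adds;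
- capture of the carbene by the 2'-benzyloxy oxygen followed by a benzyl shift;
- ionisation of the benzylic propargylic C–O bond at the Lewis acidic metal.

The fallback accepts the hydroarylation and adds the oxygen afterwards. From 13, Ph3PAuNTf2 without oxidant in CH2Cl2 should give the flav-3-ene rac-2-[5-acetoxy-2-(benzyloxy)-4-methoxyphenyl]-5,7-bis(benzyloxy)-2H-chromene F1. Epoxidation with dimethyldioxirane in acetone at low temperature gives rac-2-[5-acetoxy-2-(benzyloxy)-4-methoxyphenyl]-5,7-bis(benzyloxy)-3,4-epoxychromane F2; the oxygen is expected trans to the aryl group, and the configuration is lost in the next operation. Meinwald rearrangement with catalytic ZnI2 opens the epoxide at C4, the site stabilised by ring A, and hydride shift returns the route to 14.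

**Step 6.** The oxyphosphonium ion of the electron-rich benzylic propargylic alcohol may ionise. That would lead to C-alkylation of the phloroglucinol ring of 10, or to elimination and self-condensation, instead of O-alkylation. Fallback from 9: acetylation (Ac2O, Et3N, DMAP) gives the propargylic ester rac-1-{2-(benzyloxy)-4-methoxy-5-[(triisopropylsilyl)oxy]phenyl}prop-2-yn-1-yl acetate F3. A copper-catalysed propargylic etherification with 10 then follows, using (CuOTf)2·C6H6, an achiral bis(oxazolinyl)pyridine ligand and iPr2NEt. It runs through a copper allenylidene, delivers the phenol oxygen to the propargylic carbon, and rejoins the route at 11.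

**Step 9.** Oxidation may start at the wrong α-carbon (C2, also benzylic and next to oxygen), may run on beyond the flavonol, or the acetate may be partly hydrolysed in hot aqueous dioxane. Fallback from 14, stepwise enol oxygenation:
- Soft enolisation with TMSOTf and Et3N gives the conjugated silyl enol ether rac-2-[5-acetoxy-2-(benzyloxy)-4-methoxyphenyl]-5,7-bis(benzyloxy)-3-[(trimethylsilyl)oxy]-2H-chromene F4. Its regiochemistry can be checked before any oxidant is added.
- Rubottom oxidation with dimethyldioxirane and a mild acidic work-up gives rac-2-[5-acetoxy-2-(benzyloxy)-4-methoxyphenyl]-5,7-bis(benzyloxy)-4-hydroxychroman-3-one F5 as a mixture of diastereomers.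
- Dess–Martin periodinane oxidises this to the dione 15, which tautomerises to 16.

**Step 4.** The silyl ether may be lost under the acidic chloroiminium conditions, or substitution may be slow on the silyloxy-bearing ring. Fallback from 4: magnesium-mediated ortho-formylation of the free phenol (MgCl2, Et3N, paraformaldehyde, MeCN, reflux) places the formyl group ortho to the phenol and para to OMe, giving 2-hydroxy-4-methoxy-5-[(triisopropylsilyl)oxy]benzaldehyde F6. Benzylation (BnBr, K2CO3, DMF) then rejoins the route at 7.

**Step 7.** Fluoride or the ammonium phenoxide may cause propargyl-to-allene isomerisation of the doubly activated C–H. Fallback from 9, where the exchange is made before the ether exists: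
- TBAF gives rac-4-(benzyloxy)-5-(1-hydroxyprop-2-yn-1-yl)-2-methoxyphenol F7.
- Selective acetylation of the phenol (Ac2O, aq NaHCO3/THF, 0 °C) gives rac-4-(benzyloxy)-5-(1-hydroxyprop-2-yn-1-yl)-2-methoxyphenyl acetate F8.
- Mitsunobu etherification with 10 rejoins the route at 13.

## Further compounds

F1 | step 8 | rac-2-[5-acetoxy-2-(benzyloxy)-4-methoxyphenyl]-5,7-bis(benzyloxy)-2H-chromene | COc1cc(OCc2ccccc2)c(C2C=Cc3c(OCc4ccccc4)cc(OCc4ccccc4)cc3O2)cc1OC(C)=O
F2 | step 8 | rac-2-[5-acetoxy-2-(benzyloxy)-4-methoxyphenyl]-5,7-bis(benzyloxy)-3,4-epoxychromane | COc1cc(OCc2ccccc2)c(C2Oc3cc(OCc4ccccc4)cc(OCc4ccccc4)c3C3OC23)cc1OC(C)=O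
F3 | step 6 | rac-1-{2-(benzyloxy)-4-methoxy-5-[(triisopropylsilyl)oxy]phenyl}prop-2-yn-1-yl acetate | C#CC(OC(C)=O)c1cc(O[Si](C(C)C)(C(C)C)C(C)C)c(OC)cc1OCc1ccccc1
F4 | step 9 | rac-2-[5-acetoxy-2-(benzyloxy)-4-methoxyphenyl]-5,7-bis(benzyloxy)-3-[(trimethylsilyl)oxy]-2H-chromene | COc1cc(OCc2ccccc2)c(C2Oc3cc(OCc4ccccc4)cc(OCc4ccccc4)c3C=C2O[Si](C)(C)C)cc1OC(C)=O
F5 | step 9 | rac-2-[5-acetoxy-2-(benzyloxy)-4-methoxyphenyl]-5,7-bis(benzyloxy)-4-hydroxychroman-3-one | COc1cc(OCc2ccccc2)c(C2Oc3cc(OCc4ccccc4)cc(OCc4ccccc4)c3C(O)C2=O)cc1OC(C)=O
F6 | step 4 | 2-hydroxy-4-methoxy-5-[(triisopropylsilyl)oxy]benzaldehyde | COc1cc(O)c(C=O)cc1O[Si](C(C)C)(C(C)C)C(C)C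
F7 | step 7 | rac-4-(benzyloxy)-5-(1-hydroxyprop-2-yn-1-yl)-2-methoxyphenol | C#CC(O)c1cc(O)c(OC)cc1OCc1ccccc1
F8 | step 7 | rac-4-(benzyloxy)-5-(1-hydroxyprop-2-yn-1-yl)-2-methoxyphenyl acetate | C#CC(O)c1cc(OC(C)=O)c(OC)cc1OCc1ccccc1
A1 | alternative 1 | (Z)-1-[2,4-bis(benzyloxy)-6-hydroxyphenyl]-3-[2-(benzyloxy)-4-methoxy-5-(methoxymethoxy)phenyl]-2-methoxyprop-2-en-1-one | CO/C(=C\c1cc(OCOC)c(OC)cc1OCc1ccccc1)C(=O)c1c(O)cc(OCc2ccccc2)cc1OCc1ccccc1
A2 | alternative 1 | (Z)-3-[2-(benzyloxy)-4-methoxy-5-(methoxymethoxy)phenyl]-2-methoxyprop-2-enoic acid | CO/C(=C\c1cc(OCOC)c(OC)cc1OCc1ccccc1)C(=O)O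
A3 | alternative 1 | 3,5-bis(benzyloxy)-2-(trimethylsilyl)phenyl trifluoromethanesulfonate | C[Si](C)(C)c1c(OCc2ccccc2)cc(OCc2ccccc2)cc1OS(=O)(=O)C(F)(F)F
A4 | alternative 2 | 4-(benzyloxy)-5-(5,7-dihydroxy-3-methoxy-4-oxo-4H-chromen-2-yl)-2-methoxyphenyl acetate | COc1cc(OCc2ccccc2)c(-c2oc3cc(O)cc(O)c3c(=O)c2OC)cc1OC(C)=O
A5 | alternative 2 | 4-(benzyloxy)-5-{6-[2-(2,2-dimethyl-4,6-dioxo-1,3-dioxan-5-yl)-2-oxoethyl]-3-methoxy-4-oxo-4H-pyran-2-yl}-2-methoxyphenyl acetate | COc1cc(OCc2ccccc2)c(-c2oc(CC(=O)C3C(=O)OC(C)(C)OC3=O)cc(=O)c2OC)cc1OC(C)=O
A6 | alternative 3 | 2-[2-(benzyloxy)-4-methoxy-5-(methoxymethoxy)phenyl]-5,7-difluoro-3-methoxy-4H-chromen-4-one | COc1cc(OCc2ccccc2)c(-c2oc3cc(F)cc(F)c3c(=O)c2OC)cc1OCOC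
A7 | alternative 3 | 1-[2-(benzyloxy)-4-methoxy-5-(methoxymethoxy)phenyl]-2-methoxyethan-1-one | COCC(=O)c1cc(OCOC)c(OC)cc1OCc1ccccc1
A8 | alternative 3 | 2,4,6-trifluorobenzoyl chloride | O=C(Cl)c1c(F)cc(F)cc1F
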